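**Plan**

1. Numbering of the seco chain: C1 lactone C=O, C2 (Me), C3 (C=O), C4 (OH, CH2OH), C5, C6(Me)=C7, C8 (Me), C9, C10 (=CH2), C11=C12 (CH2OH), C13 (Et, ring O); TES = triethylsilyl, TBDPS = tert-butyldiphenylsilyl. Cuts, in order: C12–C13 (ring), C13–O (C13 and its ethyl come from propanal), C2–C3 (aldol), C10–C11 (Negishi), C5–C6 (epoxide opening), C8–C9 (alkylation).
2. Enabling feature: C13 carries the acyloxy oxygen of the 14-membered lactone and is bonded to sp2 C12 of the C10(=CH2)–C11=C12 diene. C13 can therefore enter as a planar α-acyloxyalkyl radical (from a 1-chloropropyl ester, both epimers) and C12 as an alkenylnickel (from the alkenyl bromide).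
3. Forward: the C6–C10 alkenyl iodide and the C3–C5 epoxide give the C3–C10 chain; C11–C12 is added by Negishi coupling and C1–C2 by aldol; acid plus propanal gives the 1-chloropropyl ester; the single ring is closed in step 20 by a nickel-catalyzed stereoconvergent reductive coupling; C3 oxidation and desilylation follow.
4. Stereochemistry: C8 from Evans alkylation, C4 from Sharpless epoxidation, C2 from Evans syn aldol (the C3 carbinol is temporary), C13 from the chiral nickel catalyst acting on an epimer mixture; 6E from syn-hydrozirconation, 11E from anti-bromination of a propiolate and stereoretentive couplings.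

Key step: step 20

Assumption: C2 of the β-keto lactone is taken to hold its configuration under the neutral and acidic closing steps; the ligand antipode that gives (13S) in step 20 is to be identified on a model 1-chloropropyl ester.

**Step 1**
Reactants: 1 (R)-4-benzyl-3-propanoyl-1,3-oxazolidin-2-one; 2 2,3-dibromoprop-1-ene
Product: 4 (R)-4-benzyl-3-[(S)-4-bromo-2-methylpent-4-enoyl]-1,3-oxazolidin-2-one, via sodium (Z)-enolate 3 (not isolated)
Conditions: NaN(SiMe3)2, THF, −78 °C; then 2, −78 → −40 °C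
Reagents that add atoms: none
Why: Evans asymmetric alkylation, in which the chelated sodium (Z)-enolate is attacked by the allylic bromide on the face opposite the benzyl group, should set C8 as (S) and bring in the C10 alkenyl bromide.

**Step 2**
Reactants: 4 (R)-4-benzyl-3-[(S)-4-bromo-2-methylpent-4-enoyl]-1,3-oxazolidin-2-one
Product: 5 (S)-4-bromo-2-methylpent-4-en-1-ol
Conditions: LiBH4, MeOH (1 equiv), Et2O, 0 °C
Reagents that add atoms: none
Why: Reductive cleavage of the N-acyl oxazolidinone by borohydride should give the primary alcohol and release the auxiliary without touching the alkenyl bromide or C8.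

**Step 3**
Reactants: 5 (S)-4-bromo-2-methylpent-4-en-1-ol
Product: 6 (S)-4-bromo-2-methylpent-4-enal
Conditions: DMP, CH2Cl2, 0 °C → rt
Reagents that add atoms: none
Why: Dess–Martin oxidation (hypervalent iodine, non-basic) should give the α-branched aldehyde without epimerizing C8.

**Step 4**
Reactants: 6 (S)-4-bromo-2-methylpent-4-enal
Product: 7 (S)-2-bromo-4-methylhex-1-en-5-yne
Conditions: dimethyl (1-diazo-2-oxopropyl)phosphonate, K2CO3, MeOH, 0 °C → rt
Reagents that add atoms: dimethyl (1-diazo-2-oxopropyl)phosphonate, COP(=O)(OC)C(=[N+]=[N-])C(C)=O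
Why: Seyferth–Gilbert homologation in its Ohira–Bestmann form should turn the aldehyde into the terminal alkyne (the future C6) under carbonate conditions mild enough to spare the α-stereocenter.

**Step 5**
Reactants: 7 (S)-2-bromo-4-methylhex-1-en-5-yne
Product: 9 (S)-2-bromo-4-methylhept-1-en-5-yne, via lithium acetylide 8 (not isolated)
Conditions: LiN(i-Pr)2, THF, −78 °C; MeI, −78 °C → rt
Reagents that add atoms: iodomethane, CI
Why: Deprotonation of the terminal alkyne by an amide base (which does not exchange the alkenyl bromide) followed by SN2 methylation of the acetylide should give the methyl alkyne that carries the C6 methyl group.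

**Step 6**
Reactants: 9 (S)-2-bromo-4-methylhept-1-en-5-yne
Product: 11 (4S,5E)-2-bromo-6-iodo-4-methylhepta-1,5-diene, via alkenylzirconocene chloride 10 (not isolated)
Conditions: Cp2Zr(H)Cl (1.5 equiv), THF, rt → 45 °C; I2, 0 °C
Reagents that add atoms: iodine, II
Why: Hydrozirconation–iodination, a syn addition that places zirconium on the less hindered methyl-bearing alkyne carbon followed by iodinolysis with retention, should give the (E)-trisubstituted alkenyl iodide, the alkyne reacting well before the 1,1-disubstituted bromoalkene.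

**Step 7**
Reactants: 12 2-methylidenepropane-1,3-diol
Product: 13 2-{[(tert-butyldiphenylsilyl)oxy]methyl}prop-2-en-1-ol
Conditions: NaH (1.0 equiv), THF, 0 °C; t-BuPh2SiCl (1.0 equiv)
Reagents that add atoms: tert-butyl(chloro)diphenylsilane, CC(C)(C)[Si](Cl)(c1ccccc1)c1ccccc1
Why: Monosilylation of the symmetric diol through its monosodium alkoxide (silyl ether formation) should differentiate the two hydroxymethyl arms, which is what later makes C4 a stereocenter.

**Step 8**
Reactants: 13 2-{[(tert-butyldiphenylsilyl)oxy]methyl}prop-2-en-1-ol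
Product: 14 (R)-(2-{[(tert-butyldiphenylsilyl)oxy]methyl}oxiran-2-yl)methanol
Conditions: Ti(OiPr)4 (10 mol%), D-(−)-diethyl tartrate (12 mol%), t-BuOOH, 4 Å MS, CH2Cl2, −20 °C
Reagents that add atoms: tert-butyl hydroperoxide, CC(C)(C)OO
Why: Sharpless asymmetric epoxidation of the 2-substituted allylic alcohol, with the D-(−)-tartrate complex delivering oxygen to one alkene face, should give the (R)-epoxide whose quaternary carbon becomes C4 (R) of the target.

**Step 9**
Reactants: 11 (4S,5E)-2-bromo-6-iodo-4-methylhepta-1,5-diene; 14 (R)-(2-{[(tert-butyldiphenylsilyl)oxy]methyl}oxiran-2-yl)methanol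
Product: 18 (2S,4E,6S)-8-bromo-2-{[(tert-butyldiphenylsilyl)oxy]methyl}-4,6-dimethylnona-4,8-diene-1,2-diol, via alkenyllithium 15 (not isolated), via alkenylmagnesium bromide 16 (not isolated), via chloromagnesium alkoxide 17 (not isolated)
Conditions: 11, t-BuLi (2.0 equiv), Et2O, −78 °C; MgBr2·OEt2; then 17 (from 14 + i-PrMgCl, THF, −40 °C), CuI (10 mol%), −40 → 0 °C
Reagents that add atoms: none
Why: Iodine–lithium exchange (much faster than exchange at the alkenyl bromide with exactly two equivalents at −78 °C), transmetalation to magnesium and CuI-catalyzed SN2 opening of the 2,2-disubstituted epoxide at its CH2 terminus should form C5–C6 with retention of the (E) geometry and leave the C4–O bond, hence the C4 configuration, untouched.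

**Step 10**
Reactants: 18 (2S,4E,6S)-8-bromo-2-{[(tert-butyldiphenylsilyl)oxy]methyl}-4,6-dimethylnona-4,8-diene-1,2-diol
Product: 19 bis-TES ether of 18 (primary and tertiary O–SiEt3)
Conditions: Et3SiOTf (2.5 equiv), 2,6-lutidine, CH2Cl2, −78 → 0 °C
Reagents that add atoms: triethylsilyl trifluoromethanesulfonate, CC[Si](CC)(CC)OS(=O)(=O)C(F)(F)F
Why: Silylation with a silyl triflate and a hindered pyridine base should protect the primary and the tertiary hydroxyl in one operation.

**Step 11**
Reactants: 20 ethyl prop-2-ynoate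
Product: 21 ethyl (E)-2,3-dibromoprop-2-enoate
Conditions: Br2, CH2Cl2, 0 °C → rt, dark
Reagents that add atoms: bromine, BrBr
Why: Electrophilic anti addition of bromine to the alkyne should give the dibromide with the two bromines trans, which fixes the later C11=C12 geometry.

**Step 12**
Reactants: 19 bis-TES ether of 18; 21 ethyl (E)-2,3-dibromoprop-2-enoate
Product: 24 ethyl (2E,6S,7E,10S)-2-bromo-10-{[(tert-butyldiphenylsilyl)oxy]methyl}-6,8-dimethyl-4-methylidene-10,11-bis[(triethylsilyl)oxy]undeca-2,7-dienoate, via alkenyllithium 22 (not isolated), via alkenylzinc chloride 23 (not isolated)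
Conditions: t-BuLi (2.0 equiv), Et2O, −78 °C; ZnCl2, THF; then added to 21 (1.3 equiv), Pd(PPh3)4 (5 mol%), THF, 0 °C → rt
Reagents that add atoms: none
Why: Bromine–lithium exchange at C10, transmetalation to zinc and Negishi coupling at the more electrophilic β-bromide of 21 with retention should form C10–C11 and leave the α-bromide, trans to C10, as the C12 handle.

**Step 13**
Reactants: 24 ethyl (2E)-2-bromo dienoate
Product: 25 (2E,6S,7E,10S)-2-bromo-10-{[(tert-butyldiphenylsilyl)oxy]methyl}-6,8-dimethyl-4-methylidene-10,11-bis[(triethylsilyl)oxy]undeca-2,7-dien-1-ol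
Conditions: i-Bu2AlH (2.5 equiv), CH2Cl2, −78 °C
Reagents that add atoms: none
Why: 1,2-Reduction of the unsaturated ester by the aluminium hydride should give the allylic alcohol (the C12 hydroxymethyl group) without touching the alkenyl bromide or the silyl ethers.

**Step 14**
Reactants: 25 allylic alcohol
Product: 26 tert-butyldiphenylsilyl ether of 25
Conditions: t-BuPh2SiCl, imidazole, CH2Cl2, rt
Reagents that add atoms: tert-butyl(chloro)diphenylsilane, CC(C)(C)[Si](Cl)(c1ccccc1)c1ccccc1
Why: Standard imidazole-mediated silylation should protect the primary allylic alcohol as an acid-stable silyl ether.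

**Step 15**
Reactants: 26 tert-butyldiphenylsilyl ether of 25
Product: 28 (2R,4E,6S,9E)-10-bromo-11-[(tert-butyldiphenylsilyl)oxy]-2-{[(tert-butyldiphenylsilyl)oxy]methyl}-4,6-dimethyl-8-methylidene-2-[(triethylsilyl)oxy]undeca-4,9-dienal, via alkoxydimethylsulfonium chloride 27 (not isolated)
Conditions: (COCl)2, DMSO, CH2Cl2, −78 → −40 °C; Et3N, −78 → 0 °C
Reagents that add atoms: none
Why: Swern oxidation applied directly to a primary TES ether, in which the activated sulfonium species cleaves only the primary Si–O bond and the alkoxysulfonium salt collapses to the aldehyde, should unveil C3 while the tertiary TES and both TBDPS ethers survive.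

**Step 16**
Reactants: 28 C3 aldehyde; 1 (R)-4-benzyl-3-propanoyl-1,3-oxazolidin-2-one
Product: 30 (R)-4-benzyl-3-[(2R,3R,4R,6E,8S,11E)-12-bromo-13-(TBDPS-oxy)-4-(TBDPS-oxymethyl)-3-hydroxy-2,6,8-trimethyl-10-methylidene-4-(TES-oxy)trideca-6,11-dienoyl]-1,3-oxazolidin-2-one, via dibutylboron (Z)-enolate 29 (not isolated)
Conditions: 1, n-Bu2BOTf, i-Pr2NEt, CH2Cl2, 0 °C; 28, −78 → 0 °C; pH 7 buffer, MeOH, H2O2
Reagents that add atoms: none
Why: Evans syn aldol reaction, in which the (Z)-boron enolate adds through a closed chair transition state under auxiliary control, should set C2 as (R) and the temporary C3 carbinol as (R) regardless of the adjacent quaternary C4.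

**Step 17**
Reactants: 30 aldol adduct
Product: 31 C3 TES ether of 30
Conditions: Et3SiOTf, 2,6-lutidine, CH2Cl2, −78 → 0 °C
Reagents that add atoms: triethylsilyl trifluoromethanesulfonate, CC[Si](CC)(CC)OS(=O)(=O)C(F)(F)F
Why: Silylation with the silyl triflate should protect the hindered secondary C3 hydroxyl so that the acid can later be activated.

**Step 18**
Reactants: 31 C3 TES ether of 30
Product: 33 (2R,3R,4R,6E,8S,11E)-12-bromo-13-[(tert-butyldiphenylsilyl)oxy]-4-{[(tert-butyldiphenylsilyl)oxy]methyl}-2,6,8-trimethyl-10-methylidene-3,4-bis[(triethylsilyl)oxy]trideca-6,11-dienoic acid, via lithium peroxycarboxylate 32 (not isolated)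
Conditions: LiOH, H2O2, THF/H2O, 0 °C; Na2SO3 (aq); HCl (aq) to pH 4
Reagents that add atoms: hydrogen peroxide, OO
Why: Hydroperoxide-mediated exocyclic cleavage of the N-acyl oxazolidinone should give the acid and release the auxiliary without epimerizing C2.

**Step 19**
Reactants: 33 seco acid; 34 propanal
Product: 36 1-chloropropyl ester of 33 (both C13 epimers), via acid chloride 35 (not isolated)
Conditions: 1-chloro-N,N,2-trimethylprop-1-en-1-amine, CH2Cl2, 0 °C; then 34, ZnCl2 (5 mol%), CH2Cl2, −20 → 0 °C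
Reagents that add atoms: 1-chloro-N,N,2-trimethylprop-1-en-1-amine, CC(C)=C(Cl)N(C)C
Why: Neutral acid chloride formation with the α-chloroenamine followed by ZnCl2-catalyzed addition of the acyl chloride across the aldehyde carbonyl (1-chloroalkyl ester synthesis) should give the ester with C13 formed without control, which is all the next step requires.

**Step 20**
Reactants: 36 1-chloropropyl ester of 33 (both C13 epimers)
Product: 37 bis-TES bis-TBDPS macrolactone (2R,3R,4R,6E,8S,11E,13S)
Conditions: NiBr2·glyme (20 mol%), chiral 2,2'-(cyclopropane-1,1-diyl)bis(cis-3a,8a-dihydro-8H-indeno[1,2-d]oxazole) (24 mol%; ligand antipode chosen for the 13S lactone), Mn (3 equiv), NaI (0.5 equiv), DMA/THF, 0 °C, syringe-pump addition of 36 (final 2 mM)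
Reagents that add atoms: none
Why: Proposed new method: zerovalent nickel carrying the chiral bis(oxazoline) should add to the C12–Br bond; after one-electron reduction by Mn the alkenylnickel abstracts chlorine (or iodine after exchange with NaI) from C13 of the same molecule, and the planar, oxygen-stabilized α-acyloxyalkyl radical is recaptured at nickel to give a trivalent alkenyl(alkyl)nickel species that reductively eliminates the C12–C13 bond. The closest known reaction types are the nickel-catalyzed enantioconvergent reductive cross-coupling of alkenyl bromides with racemic secondary alkyl chlorides, the nickel/bis(oxazoline) enantioconvergent couplings of racemic 1-haloalkyl esters, and nickel-catalyzed reductive C(sp2)–C(sp3) macrocyclizations; what is new is their combination in one ring-closing event. The 14-membered lactone closes by radical capture at the metal and reductive elimination from a 15-membered nickelacycle (not by radical addition to an alkene), which high dilution and rebound on the same nickel centre should favour over oligomerization. The new C13 stereocenter is controlled by the ligand: both C13 epimers of 36 give the same radical, so the mixture should converge on (13S), with the resident C2, C3, C4 and C8 centres acting only as a matched or mismatched bias. The (11E) geometry is carried over from the alkenyl bromide with retention. The step needs chemoselectivity (oxidative addition at C(sp2)–Br only, halogen abstraction at C(sp3)–Cl only, no nickel insertion into the allylic ester that is formed), which the bromide/chloride pairing, the nitrogen ligand and the low temperature should secure.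

**Step 21**
Reactants: 37 bis-TES bis-TBDPS macrolactone
Product: 38 C3,C4-diol macrolactone (2R,3R,4R,6E,8S,11E,13S), both TBDPS ethers kept
Conditions: p-TsOH·H2O (20 mol%), MeOH/CH2Cl2, 0 °C
Reagents that add atoms: none
Why: Acid-catalyzed methanolysis of silyl ethers should remove both TES groups, which are several orders of magnitude more acid-labile than the TBDPS ethers.

**Step 22**
Reactants: 38 C3,C4-diol macrolactone
Product: 39 bis-TBDPS ether of the target (2R,4R,6E,8S,11E,13S)
Conditions: IBX, DMSO, rt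
Reagents that add atoms: none
Why: IBX oxidation should convert the secondary C3 alcohol into the ketone without cleaving the adjacent 1,2-diol and, being neutral, without epimerizing the now doubly activated C2.

**Step 23**
Reactants: 39 bis-TBDPS ether of the target
Product: 40 CNP0104552.3, (2R,4R,6E,8S,11E,13S)-13-ethyl-4-hydroxy-4,12-bis(hydroxymethyl)-2,6,8-trimethyl-10-methylidene 14-membered 3-oxo lactone
Conditions: HF·pyridine, pyridine, THF, 0 °C → rt
Reagents that add atoms: none
Why: Fluoride-mediated desilylation in a buffered acidic medium should remove both primary TBDPS ethers without enolizing the β-keto lactone or triggering retro-aldol loss of the C4 hydroxymethyl group.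

**Compound list**

1 | (R)-4-benzyl-3-propanoyl-1,3-oxazolidin-2-one | CCC(=O)N1[C@H](Cc2ccccc2)COC1=O | starting material
2 | 2,3-dibromoprop-1-ene | C=C(Br)CBr | starting material
3 | sodium (Z)-enolate of 1 | C/C=C(\[O-])N1[C@H](Cc2ccccc2)COC1=O.[Na+] | intermediate
4 | (R)-4-benzyl-3-[(S)-4-bromo-2-methylpent-4-enoyl]-1,3-oxazolidin-2-one | C=C(Br)C[C@H](C)C(=O)N1[C@H](Cc2ccccc2)COC1=O | intermediate
5 | (S)-4-bromo-2-methylpent-4-en-1-ol | C=C(Br)C[C@H](C)CO | intermediate
6 | (S)-4-bromo-2-methylpent-4-enal | C=C(Br)C[C@H](C)C=O | intermediate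
7 | (S)-2-bromo-4-methylhex-1-en-5-yne | C=C(Br)C[C@H](C)C#C | intermediate
8 | lithium acetylide of 7 | C=C(Br)C[C@H](C)C#C[Li] | intermediate
9 | (S)-2-bromo-4-methylhept-1-en-5-yne | C=C(Br)C[C@H](C)C#CC | intermediate
10 | alkenylzirconocene chloride from 9 (Cp2ZrCl on C6, trans to C8) | Cl[Zr](C1C=CC=C1)(C1C=CC=C1)/C(C)=C/[C@@H](C)CC(Br)=C | intermediate
11 | (4S,5E)-2-bromo-6-iodo-4-methylhepta-1,5-diene | I/C(C)=C/[C@@H](C)CC(Br)=C | intermediate
12 | 2-methylidenepropane-1,3-diol | C=C(CO)CO | starting material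
13 | 2-{[(tert-butyldiphenylsilyl)oxy]methyl}prop-2-en-1-ol | C=C(CO)CO[Si](c1ccccc1)(c1ccccc1)C(C)(C)C | intermediate
14 | (R)-(2-{[(tert-butyldiphenylsilyl)oxy]methyl}oxiran-2-yl)methanol | OC[C@]1(CO[Si](c2ccccc2)(c2ccccc2)C(C)(C)C)CO1 | intermediate
15 | alkenyllithium from 11 (Li in place of I, geometry retained) | [Li]/C(C)=C/[C@@H](C)CC(Br)=C | intermediate
16 | alkenylmagnesium bromide from 11 (MgBr in place of I) | Br[Mg]/C(C)=C/[C@@H](C)CC(Br)=C | intermediate
17 | chloromagnesium alkoxide of 14 | Cl[Mg]OC[C@]1(CO[Si](c2ccccc2)(c2ccccc2)C(C)(C)C)CO1 | intermediate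
18 | (2S,4E,6S)-8-bromo-2-{[(tert-butyldiphenylsilyl)oxy]methyl}-4,6-dimethylnona-4,8-diene-1,2-diol | OC[C@](O)(CO[Si](c1ccccc1)(c1ccccc1)C(C)(C)C)C/C(C)=C/[C@@H](C)CC(Br)=C | intermediate
19 | (2S,4E,6S)-8-bromo-2-{[(tert-butyldiphenylsilyl)oxy]methyl}-4,6-dimethyl-1,2-bis[(triethylsilyl)oxy]nona-4,8-diene | CC[Si](CC)(CC)OC[C@](O[Si](CC)(CC)CC)(CO[Si](c1ccccc1)(c1ccccc1)C(C)(C)C)C/C(C)=C/[C@@H](C)CC(Br)=C | intermediate
20 | ethyl prop-2-ynoate | C#CC(=O)OCC | starting material
21 | ethyl (E)-2,3-dibromoprop-2-enoate | CCOC(=O)/C(Br)=C\Br | intermediate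
22 | alkenyllithium from 19 (Li in place of Br at C10) | CC[Si](CC)(CC)OC[C@](O[Si](CC)(CC)CC)(CO[Si](c1ccccc1)(c1ccccc1)C(C)(C)C)C/C(C)=C/[C@@H](C)CC([Li])=C | intermediate
23 | alkenylzinc chloride from 19 (ZnCl in place of Br at C10) | CC[Si](CC)(CC)OC[C@](O[Si](CC)(CC)CC)(CO[Si](c1ccccc1)(c1ccccc1)C(C)(C)C)C/C(C)=C/[C@@H](C)CC([Zn]Cl)=C | intermediate
24 | ethyl (2E,6S,7E,10S)-2-bromo-10-{[(tert-butyldiphenylsilyl)oxy]methyl}-6,8-dimethyl-4-methylidene-10,11-bis[(triethylsilyl)oxy]undeca-2,7-dienoate | CC[Si](CC)(CC)OC[C@](O[Si](CC)(CC)CC)(CO[Si](c1ccccc1)(c1ccccc1)C(C)(C)C)C/C(C)=C/[C@@H](C)CC(=C)/C=C(/Br)C(=O)OCC | intermediate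
25 | (2E,6S,7E,10S)-2-bromo-10-{[(tert-butyldiphenylsilyl)oxy]methyl}-6,8-dimethyl-4-methylidene-10,11-bis[(triethylsilyl)oxy]undeca-2,7-dien-1-ol | CC[Si](CC)(CC)OC[C@](O[Si](CC)(CC)CC)(CO[Si](c1ccccc1)(c1ccccc1)C(C)(C)C)C/C(C)=C/[C@@H](C)CC(=C)/C=C(/Br)CO | intermediate
26 | tert-butyldiphenylsilyl ether of 25 (C12–CH2O–TBDPS; C3–O–TES, C4–O–TES, C4–CH2O–TBDPS) | CC[Si](CC)(CC)OC[C@](O[Si](CC)(CC)CC)(CO[Si](c1ccccc1)(c1ccccc1)C(C)(C)C)C/C(C)=C/[C@@H](C)CC(=C)/C=C(/Br)CO[Si](c1ccccc1)(c1ccccc1)C(C)(C)C | intermediate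
27 | alkoxydimethylsulfonium chloride from 26 (Me2S+–O on the C3 carbon) | C[S+](C)OC[C@](O[Si](CC)(CC)CC)(CO[Si](c1ccccc1)(c1ccccc1)C(C)(C)C)C/C(C)=C/[C@@H](C)CC(=C)/C=C(/Br)CO[Si](c1ccccc1)(c1ccccc1)C(C)(C)C.[Cl-] | intermediate
28 | (2R,4E,6S,9E)-10-bromo-11-[(tert-butyldiphenylsilyl)oxy]-2-{[(tert-butyldiphenylsilyl)oxy]methyl}-4,6-dimethyl-8-methylidene-2-[(triethylsilyl)oxy]undeca-4,9-dienal | O=C[C@](O[Si](CC)(CC)CC)(CO[Si](c1ccccc1)(c1ccccc1)C(C)(C)C)C/C(C)=C/[C@@H](C)CC(=C)/C=C(/Br)CO[Si](c1ccccc1)(c1ccccc1)C(C)(C)C | intermediate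
29 | di-n-butylboron (Z)-enolate of 1 | C/C=C(\OB(CCCC)CCCC)N1[C@H](Cc2ccccc2)COC1=O | intermediate
30 | (R)-4-benzyl-3-[(2R,3R,4R,6E,8S,11E)-12-bromo-13-[(tert-butyldiphenylsilyl)oxy]-4-{[(tert-butyldiphenylsilyl)oxy]methyl}-3-hydroxy-2,6,8-trimethyl-10-methylidene-4-[(triethylsilyl)oxy]trideca-6,11-dienoyl]-1,3-oxazolidin-2-one | O=C(N1[C@H](Cc2ccccc2)COC1=O)[C@H](C)[C@@H](O)[C@](O[Si](CC)(CC)CC)(CO[Si](c1ccccc1)(c1ccccc1)C(C)(C)C)C/C(C)=C/[C@@H](C)CC(=C)/C=C(/Br)CO[Si](c1ccccc1)(c1ccccc1)C(C)(C)C | intermediate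
31 | C3 triethylsilyl ether of 30 | O=C(N1[C@H](Cc2ccccc2)COC1=O)[C@H](C)[C@@H](O[Si](CC)(CC)CC)[C@](O[Si](CC)(CC)CC)(CO[Si](c1ccccc1)(c1ccccc1)C(C)(C)C)C/C(C)=C/[C@@H](C)CC(=C)/C=C(/Br)CO[Si](c1ccccc1)(c1ccccc1)C(C)(C)C | intermediate
32 | lithium peroxycarboxylate corresponding to acid 33 | [Li+].[O-]OC(=O)[C@H](C)[C@@H](O[Si](CC)(CC)CC)[C@](O[Si](CC)(CC)CC)(CO[Si](c1ccccc1)(c1ccccc1)C(C)(C)C)C/C(C)=C/[C@@H](C)CC(=C)/C=C(/Br)CO[Si](c1ccccc1)(c1ccccc1)C(C)(C)C | intermediate
33 | (2R,3R,4R,6E,8S,11E)-12-bromo-13-[(tert-butyldiphenylsilyl)oxy]-4-{[(tert-butyldiphenylsilyl)oxy]methyl}-2,6,8-trimethyl-10-methylidene-3,4-bis[(triethylsilyl)oxy]trideca-6,11-dienoic acid | OC(=O)[C@H](C)[C@@H](O[Si](CC)(CC)CC)[C@](O[Si](CC)(CC)CC)(CO[Si](c1ccccc1)(c1ccccc1)C(C)(C)C)C/C(C)=C/[C@@H](C)CC(=C)/C=C(/Br)CO[Si](c1ccccc1)(c1ccccc1)C(C)(C)C | intermediate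
34 | propanal | CCC=O | starting material
35 | acid chloride of 33 | ClC(=O)[C@H](C)[C@@H](O[Si](CC)(CC)CC)[C@](O[Si](CC)(CC)CC)(CO[Si](c1ccccc1)(c1ccccc1)C(C)(C)C)C/C(C)=C/[C@@H](C)CC(=C)/C=C(/Br)CO[Si](c1ccccc1)(c1ccccc1)C(C)(C)C | intermediate
36 | (1RS)-1-chloropropyl ester of 33 (both C13 epimers) | CCC(Cl)OC(=O)[C@H](C)[C@@H](O[Si](CC)(CC)CC)[C@](O[Si](CC)(CC)CC)(CO[Si](c1ccccc1)(c1ccccc1)C(C)(C)C)C/C(C)=C/[C@@H](C)CC(=C)/C=C(/Br)CO[Si](c1ccccc1)(c1ccccc1)C(C)(C)C | intermediate
37 | 14-membered lactone (2R,3R,4R,6E,8S,11E,13S): 13-ethyl, 2,6,8-trimethyl, 10-methylidene, 3,4-bis(triethylsilyloxy), 4- and 12-(tert-butyldiphenylsilyloxymethyl) | C=C1/C=C(\CO[Si](c2ccccc2)(c2ccccc2)C(C)(C)C)[C@H](CC)OC(=O)[C@H](C)[C@@H](O[Si](CC)(CC)CC)[C@](O[Si](CC)(CC)CC)(CO[Si](c2ccccc2)(c2ccccc2)C(C)(C)C)C/C(C)=C/[C@@H](C)C1 | intermediate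
38 | 14-membered lactone (2R,3R,4R,6E,8S,11E,13S): 3,4-dihydroxy, 4- and 12-(tert-butyldiphenylsilyloxymethyl), otherwise as 37 | C=C1/C=C(\CO[Si](c2ccccc2)(c2ccccc2)C(C)(C)C)[C@H](CC)OC(=O)[C@H](C)[C@@H](O)[C@](O)(CO[Si](c2ccccc2)(c2ccccc2)C(C)(C)C)C/C(C)=C/[C@@H](C)C1 | intermediate
39 | 14-membered 3-oxo lactone (2R,4R,6E,8S,11E,13S): 4-hydroxy, 4- and 12-(tert-butyldiphenylsilyloxymethyl) (bis-TBDPS ether of the target) | C=C1/C=C(\CO[Si](c2ccccc2)(c2ccccc2)C(C)(C)C)[C@H](CC)OC(=O)[C@H](C)C(=O)[C@](O)(CO[Si](c2ccccc2)(c2ccccc2)C(C)(C)C)C/C(C)=C/[C@@H](C)C1 | intermediate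
40 | CNP0104552.3; (3R,5R,7E,9S,12E,14S)-14-ethyl-5-hydroxy-5,13-bis(hydroxymethyl)-3,7,9-trimethyl-11-methylideneoxacyclotetradeca-7,12-diene-2,4-dione | C=C1/C=C(\CO)[C@H](CC)OC(=O)[C@H](C)C(=O)[C@](O)(CO)C/C(C)=C/[C@@H](C)C1 | target

**Step count**

Total: 23 steps. Longest linear sequence: 20 steps (steps 1–6, 9, 10, 12–23).

**Steps most likely to fail**

Step 20 (the ring closure). Ring closure may lose out to intermolecular coupling and give oligomers; either carbon–halogen bond may be reduced without coupling; nickel may insert into the allylic C13–O bond of the product; facial control at C13 may be weak or mismatched with the resident stereocenters in the macrocyclic transition state. The fallback uses known chemistry, sets out from 31 and returns at 37. The alkenyl bromide of 31 is added to propanal 34 in a Nozaki–Hiyama–Kishi reaction (CrCl2, NiCl2 cat., chiral sulfonamide ligand, THF) to give the (13S)-allylic alcohol F1. LiOH/H2O2 then removes the auxiliary to give the seco hydroxy acid F2, in which the C13 hydroxyl is the only free one. Yamaguchi macrolactonization (2,4,6-trichlorobenzoyl chloride, Et3N, then DMAP, toluene, high dilution) closes the same 14-membered ring at the O–C1 bond and gives 37.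

Step 19 (1-chloropropyl ester). ZnCl2 may strip silyl ethers or ionize allylic positions; C2 may epimerize through the ketene of acid chloride 35; the chloroalkyl ester may hydrolyze during isolation. The fallback sets out from 33 and returns at 36. Ru-catalyzed anti-Markovnikov addition of acid 33 to propyne ([RuCl2(p-cymene)]2, P(4-ClC6H4)3, DMAP, toluene) gives the (Z)-prop-1-enyl ester F3. Markovnikov addition of HCl (1 equiv, Et2O, −40 °C) across the enol ester double bond then gives 36 without an acid chloride or a Lewis acid.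

Step 9 (fragment union). Bromine–lithium exchange at C10 may compete and destroy the alkenyl bromide; attack at the neopentyl-type epoxide carbon may be slow; the epoxy alkoxide may rearrange. The fallback avoids halogen–metal exchange altogether, sets out from 7 and 14, and returns at 19. Epoxy alcohol 14 is silylated (Et3SiCl, imidazole) to its TES ether F4. Lithium acetylide 8, made from 7 with LiN(i-Pr)2, opens F4 at the CH2 terminus (BF3·OEt2, THF, −78 °C) to give the homopropargylic tertiary alcohol F5. Hydroxyl-directed trans-hydrostannation ([Cp*RuCl]4, Bu3SnH) places tin on C6 and gives the (Z)-alkenylstannane F6. Iodinolysis (I2) gives the (Z)-alkenyl iodide F7. Negishi methylation (MeZnCl, Pd(PPh3)4; the C–I bond reacts before the C–Br bond) gives the (E)-trisubstituted alkene F8, and Et3SiOTf/2,6-lutidine then gives 19.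

**Further compounds**

F1 | step 20 | imide 31 with C12–Br replaced by (S)-CH(OH)CH2CH3 (C13 allylic alcohol) | O=C(N1[C@H](Cc2ccccc2)COC1=O)[C@H](C)[C@@H](O[Si](CC)(CC)CC)[C@](O[Si](CC)(CC)CC)(CO[Si](c1ccccc1)(c1ccccc1)C(C)(C)C)C/C(C)=C/[C@@H](C)CC(=C)/C=C(/[C@@H](O)CC)CO[Si](c1ccccc1)(c1ccccc1)C(C)(C)C
F2 | step 20 | (13S)-13-hydroxy seco acid (carboxylic acid of F1 after removal of the auxiliary) | OC(=O)[C@H](C)[C@@H](O[Si](CC)(CC)CC)[C@](O[Si](CC)(CC)CC)(CO[Si](c1ccccc1)(c1ccccc1)C(C)(C)C)C/C(C)=C/[C@@H](C)CC(=C)/C=C(/[C@@H](O)CC)CO[Si](c1ccccc1)(c1ccccc1)C(C)(C)C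
F3 | step 19 | (Z)-prop-1-en-1-yl ester of acid 33 | C/C=C\OC(=O)[C@H](C)[C@@H](O[Si](CC)(CC)CC)[C@](O[Si](CC)(CC)CC)(CO[Si](c1ccccc1)(c1ccccc1)C(C)(C)C)C/C(C)=C/[C@@H](C)CC(=C)/C=C(/Br)CO[Si](c1ccccc1)(c1ccccc1)C(C)(C)C
F4 | step 9 | triethylsilyl ether of epoxy alcohol 14 (configuration of 14 unchanged) | CC[Si](CC)(CC)OC[C@]1(CO[Si](c2ccccc2)(c2ccccc2)C(C)(C)C)CO1
F5 | step 9 | homopropargylic tertiary alcohol from F4 and acetylide 8 (C4–OH, C5–C6≡C7; C4 and C8 as in 18) | CC[Si](CC)(CC)OC[C@](O)(CO[Si](c1ccccc1)(c1ccccc1)C(C)(C)C)CC#C[C@@H](C)CC(Br)=C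
F6 | step 9 | (Z)-alkenylstannane from F5 (Bu3Sn on C6, cis to C8) | CC[Si](CC)(CC)OC[C@](O)(CO[Si](c1ccccc1)(c1ccccc1)C(C)(C)C)C/C(=C/[C@@H](C)CC(Br)=C)[Sn](CCCC)(CCCC)CCCC
F7 | step 9 | (Z)-alkenyl iodide from F6 (I on C6, cis to C8) | CC[Si](CC)(CC)OC[C@](O)(CO[Si](c1ccccc1)(c1ccccc1)C(C)(C)C)C/C(I)=C/[C@@H](C)CC(Br)=C
F8 | step 9 | tertiary alcohol with the (E)-C6(CH3)=C7 alkene (18 with its primary hydroxyl as TES ether) | CC[Si](CC)(CC)OC[C@](O)(CO[Si](c1ccccc1)(c1ccccc1)C(C)(C)C)C/C(C)=C/[C@@H](C)CC(Br)=C
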